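## Structural features

Locants used throughout: ring A carbons a1–a7 (methyl on a1, carbonyl on a3, hydroxyl on a4), ring B atoms O1 (on a6), C2, C3, C4 (on a7), diene carbons C5–C8, primes for the right half.

- The target is two troponoid chromans: each half is a 2-hydroxytropone (ring A, seven-membered) fused through the a6–a7 bond to a dihydropyran (ring B).
- The halves are joined from C2 to C2′ by an (E,E)-buta-1,3-diene.
- The left half has two adjacent stereocentres, C2 (R) and the methyl-bearing C3 (R), trans to each other. The right half has only C2′ (R); C3′ and C4′ are methylenes.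
- The tropolones and their ethers are the fragile part. Electron-transfer reagents and hydride reduce them, nucleophiles attack their oxygen-bearing carbons (they are vinylogous esters), and they chelate metals.
- The C2–O1 and C2′–O1′ bonds are dienylic ethers whose oxygen is a vinylogous carboxylate, so the finished skeleton is acid-labile.
- The real difficulty is a regiodefined, pentasubstituted seven-membered ring (oxygen on a3, a4, a6; carbon on a7, a1) with the trans C2/C3 pair built next to it, using only reagents the tropone survives.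
- The key step exploits the fact that C4 is a one-carbon bridge from a7 to C3 while the neighbouring a6 carries O1. An aldehyde on a7 (the future C4) and an acceptor hung on the a6 oxygen through C2 are then placed for a six-membered closure at C3.

## Logic of the disconnections

**33 from 32.** The two O–CH3 bonds on the a4 and a4′ oxygens are cut last. The tropolone hydroxyls would quench bases and bind palladium and chromium earlier. The forward step must be a mild vinylogous-ester hydrolysis that leaves the acid-labile C2–O1 and C2′–O1′ bonds alone.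

**32 from 24 and 31.** The C6–C7 single bond of the diene is cut. This divides the molecule into halves of equal size and lets both alkene geometries be fixed before the halves meet. The forward coupling must retain both geometries and use only a mild base.

**24 from 23, 22, 21; 31 from 30, 29.** The C5=C6 and C7=C8 bonds are each cut to an aldehyde on C2 or C2′ plus a one-carbon unit. Both halves then end in the same primary alcohol function. The forward olefinations must be non-basic, because the aldehydes are α-aryloxy and epimerisable, and must be E-selective.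

**21 from 20, 19, 18.** The two C4–H bonds are traced back to the C4 ketone that the key step necessarily leaves. The forward removal must not pass through a C4 cation: next to a protonated tropone it would form poorly, and it could lose the C3 proton. A radical deoxygenation of the derived alcohol is chosen.

**18 from 17 and 16.** A C–H bond of the C3 methyl is traced back to the C–S bond of a sulfonylmethyl group. Direct reductive cleavage needs electron-transfer reagents that would reduce the tropone first. The forward path instead uses what a β-sulfonyl ketone does by nature: E1cB loss of sulfinate to 17, then conjugate reduction. The price is that C3 becomes trigonal and is set again, under thermodynamic control relayed from C2. The configuration set in the key step is what the fallback for step 14 relies on.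

**16 from 15 (key step).** The C3–C4 bond is cut. Both carbons are electrophilic in 15 (aldehyde carbon and the β-carbon of a vinyl sulfone), so the forward step needs polarity reversal at the aldehyde. The gain is the whole of ring B with the O1–C2 bond already present, from a monocyclic troponoid.

**15 from 8 and 14.** The a6–O1 bond is cut. The forward step is an addition–elimination at a6 of the β-methoxy enal by the secondary hydroxyl of 14 under acid catalysis. The carbinol C–O bond is never broken, so C2 is transferred with retention. No alkoxide is formed, so the silyl group cannot migrate and the vinyl sulfone cannot be attacked or isomerised. The structures of 15, 16 and 33 were cross-checked and are mutually consistent: C2 keeps one spatial arrangement (R) throughout, and C3 is S in 16 and R in 33 only because the CIP ranking changes. With retention at C2, the R antipode 9 is the correct chiral-pool source.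

**14 from 13, 12, 10 and 11; 10 from 9.** The vinyl sulfone C=C bond is cut to the chiral-pool aldehyde and the sulfonyl phosphonate; the primary silyl ether and the acetonide are protecting-group changes. The forward olefination must be E-selective and must not epimerise the α-alkoxy aldehyde.

**8 from 7; 7 from 6.** The a7–CHO bond is cut to a C–Br bond, then the a4 O–methyl bond. The bromine marks a7 unambiguously, which electrophilic formylation of a hydroxytropone would not (a5 competes). The forward O-methylation is ambident over the a3 and a4 oxygens and needs a separation.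

**6 from 5, 4, 3, 2 and 1.** Ring A is traced back to a six-membered ring plus one carbon: a7 is inserted between a1 and a6 as a dihalocarbene carbon, and the a3/a4 oxygens come from an alkene. This reduces the tropolone to a cheap arene. The carbene must select the enol ether double bond, and the cyclopropane must open only after the 1,2-dione is in place.

**29 from 28 and 27; 27 from 26, 25 and 7; 25 from 10.** The a6′–O1′ bond is cut (the same acid-catalysed addition–elimination, now intramolecular), then the a7′–C4′ bond (sp2–sp3 coupling at the bromide). The right half is thus closed at oxygen and the left half at carbon, both from the common bromide 7 and the common aldehyde 10. The forward ring closure must prefer the secondary hydroxyl (six-membered ring) over the primary one.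

## Other disconnections considered

**Alternative 1:** The cut is the a1=a2 double bond of ring A. In the forward step RuCl2(=CHPh)(PCy3)(H2IMes), the second-generation Grubbs catalyst, would join the isopropenyl group on a7 to the vinyl ketone at the end of the a6 side chain of the triene A2. This closes the seven-membered ring to the cycloheptadienone A1; desilylation, oxidation at a4 and tautomerisation would then give the tropolone.
- In its favour: ring B and the C2/C3 pair are made before any tropone exists, so no reduction has to be run beside a tropone. On this point it is better than the chosen plan. The positions of the ring A oxygens are fixed by the chain, so there is no ambident O-alkylation as in step 5; this is also better.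
- Against it here: the metathesis must form a trisubstituted enone in a seven-membered ring from a 1,1-disubstituted alkene and an electron-poor vinyl ketone, next to a tetrasubstituted enol ether. A2 is a sensitive cyclic enol ether that takes many steps to assemble. Each half needs its own ring A construction, whereas 7 serves both halves in the chosen plan.
- Comparison: both plans close one ring with one new bond in the key step. The alternative wins on functional-group tolerance after the key step and loses on step economy and on the likelihood of the ring closure itself.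

**Alternative 2:** The cuts are C2–C5 and C2′–C8. In the forward step [Rh(OH)(cod)]2 (monovalent rhodium) with a chiral diene ligand would transfer the two alkenyl ends of the bis(boronate) A4 in turn to C2 of the 3-methylpyranone A5 and to C2′ of the unsubstituted pyranone A6, giving the bis(pyran-4-one) A3.
- In its favour: it is the most convergent plan and clearly better in step economy. C2 and C2′ are set by the catalyst and not taken from the chiral pool, and the diene geometry is carried in A4, which is the equal of the Suzuki union used here.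
- Against it here: A5 is an α-substituted acceptor, a slow substrate for conjugate addition of an alkenyl group. The two ends of A4 must be told apart in one flask, and the second alkenylboronate can protodeboronate meanwhile. C3 would be set by enolate protonation, so it depends on the same thermodynamic trans preference as the chosen plan (equal on this point). A3 then has two C4 ketones to remove beside two tropones and the diene, which is harder than in the chosen plan, where the single ketone is removed before the diene exists.
- Comparison: better on bond count per step and on C2/C2′ control; worse on chemoselectivity in the key step and on everything after it.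

**Alternative 3:** The cuts are a4–a5 and a6–a7. In the forward step, base-induced loss of acetate from the acetoxypyranone A8 would give a 3-oxidopyrylium ylide. This adds across the tethered ethynyl ether and closes ring A and ring B together as the oxygen-bridged cycloheptadienone A7; opening of the bridge would give the tropolone.
- In its favour: two rings form in one step. C4 is a methylene from the outset and no sulfonyl group is needed, so the whole post-key-step burden of the chosen plan (steps 13–17) disappears; on this point it is better. C2 and C3 are set in an open-chain tether by standard methods, equal or better than the chosen plan. The a4 oxygen comes from the bridge, so its position is defined.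
- Against it here: the ynol ether tether is sensitive to acid and water. Opening the bridge at the quaternary a7 needs acid that also threatens the enol ether a5=a6–O1. A8 requires a long furan-to-pyranone sequence, and the right half would need a second, different cycloaddition substrate.
- Comparison: a pericyclic closure against an organocatalytic polarity reversal; better after the key step, worse before it, and without the shared intermediates (7, 10) that shorten the chosen plan.

Key step: step 12

Assumption: the oxygen of the tropolone that carries the methyl group is a spectator choice; the route is drawn with methyl on the a4 oxygen (carbonyl on a3), and the a3-O-methyl isomer would behave alike and converge on 33.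

## Steps

Step 1
Reactants: 1 2-methylanisole
Product: 2 1-methoxy-2-methylcyclohexa-1,4-diene
Conditions: Li, NH3 (l), t-BuOH, THF, −78 to −33 °C; NH4Cl
Reagents that add atoms: none
Why: Birch reduction; both donor-bearing carbons should stay sp2, giving the diene with a tetrasubstituted enol ether (future a1=a6) and an isolated disubstituted alkene (future a3=a4).

Step 2
Reactants: 2 1-methoxy-2-methylcyclohexa-1,4-diene
Product: 3 7,7-dibromo-1-methoxy-6-methylbicyclo[4.1.0]hept-3-ene (racemic)
Conditions: CHBr3, KOt-Bu, pentane, −20 to 0 °C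
Reagents that add atoms: bromoform, BrC(Br)Br
Why: Dibromocarbene [2+1] cycloaddition; the electrophilic carbene should take the electron-rich enol ether in preference to the disubstituted alkene, which places the future a7 between a1 and a6.

Step 3
Reactants: 3 7,7-dibromo-1-methoxy-6-methylbicyclo[4.1.0]hept-3-ene
Product: 4 7,7-dibromo-1-methoxy-6-methylbicyclo[4.1.0]heptane-3,4-diol (cis-diol, racemic, face relative to the cyclopropane immaterial)
Conditions: OsO4 (cat.), N-methylmorpholine N-oxide, acetone–H2O, 0 °C
Reagents that add atoms: osmium tetroxide, O=[Os](=O)(=O)=O (catalytic; its oxygen is restored from N-methylmorpholine N-oxide, C[N+]1([O-])CCOCC1, and water, O)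
Why: Upjohn syn-dihydroxylation of the only remaining alkene installs the a3 and a4 oxygens; both new centres are destroyed in step 4, so facial selectivity does not matter.

Step 4
Reactants: 4 7,7-dibromo-1-methoxy-6-methylbicyclo[4.1.0]heptane-3,4-diol
Product: 6 5-bromo-2-hydroxy-4-methoxy-6-methylcyclohepta-2,4,6-trien-1-one, via bicyclic 1,2-diketone 5 (not isolated)
Conditions: (CF3CO)2O, DMSO, CH2Cl2, −60 °C; then Et3N, −60 °C to rt
Reagents that add atoms: none
Why: Swern-type double oxidation gives the 1,2-dione, whose enol should trigger methoxy-assisted opening of the gem-dibromocyclopropane with loss of HBr and tautomerisation to the tropolone; this is the established gem-dihalocyclopropane ring expansion to halotropolones.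

Step 5
Reactants: 6 5-bromo-2-hydroxy-4-methoxy-6-methylcyclohepta-2,4,6-trien-1-one
Product: 7 5-bromo-2,4-dimethoxy-6-methylcyclohepta-2,4,6-trien-1-one
Conditions: Me2SO4, K2CO3, acetone, 50 °C; chromatographic separation from the regioisomeric O-methyl ether
Reagents that add atoms: dimethyl sulfate, COS(=O)(=O)OC
Why: O-alkylation of the tropolonate; the anion is ambident over the two vicinal oxygens, so the isomeric ether is expected beside 7, is removed here and can be returned to 6 by mild alkaline hydrolysis.

Step 6
Reactants: 7 5-bromo-2,4-dimethoxy-6-methylcyclohepta-2,4,6-trien-1-one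
Product: 8 2,4-dimethoxy-7-methyl-5-oxocyclohepta-1,3,6-triene-1-carbaldehyde (the 5-formyl analogue of 7)
Conditions: Pd(OAc)2 (cat.), (1-Ad)2P(n-Bu), CO/H2 (1:1, 5 bar), TMEDA, PhMe, 100 °C
Reagents that add atoms: carbon monoxide, [C-]#[O+]
Why: Palladium-catalysed reductive carbonylation (formylation) of the C–Br bond; oxidative addition at bromotropolone derivatives is known from their carbonylations and cross-couplings.

Step 7
Reactants: 9 (R)-solketal, [(4R)-2,2-dimethyl-1,3-dioxolan-4-yl]methanol
Product: 10 (4S)-2,2-dimethyl-1,3-dioxolane-4-carbaldehyde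
Conditions: (COCl)2, DMSO, CH2Cl2, −78 °C; Et3N; used crude
Reagents that add atoms: none
Why: Swern oxidation; low temperature and non-aqueous isolation should keep the α-alkoxy aldehyde configurationally intact (the descriptor changes from R to S through CIP ranking only).

Step 8
Reactants: 10 (4S)-2,2-dimethyl-1,3-dioxolane-4-carbaldehyde; 11 diethyl [(phenylsulfonyl)methyl]phosphonate
Product: 12 (4R)-2,2-dimethyl-4-[(E)-2-(phenylsulfonyl)ethenyl]-1,3-dioxolane
Conditions: NaH, THF, 0 °C to rt
Reagents that add atoms: none
Why: Horner–Wadsworth–Emmons olefination with a sulfonyl-stabilised phosphonate anion, which is reliably E-selective and delivers the future Stetter acceptor directly.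

Step 9
Reactants: 12 (4R)-2,2-dimethyl-4-[(E)-2-(phenylsulfonyl)ethenyl]-1,3-dioxolane
Product: 13 (2R,3E)-4-(phenylsulfonyl)but-3-ene-1,2-diol
Conditions: AcOH–H2O (4:1), 40 °C
Reagents that add atoms: none
Why: Acid hydrolysis of the acetonide; the electron-poor allylic system cannot ionise, so the stereocentre should be untouched.

Step 10
Reactants: 13 (2R,3E)-4-(phenylsulfonyl)but-3-ene-1,2-diol
Product: 14 (2R,3E)-1-[(tert-butyldimethylsilyl)oxy]-4-(phenylsulfonyl)but-3-en-2-ol
Conditions: t-BuMe2SiCl, imidazole, CH2Cl2, −10 °C
Reagents that add atoms: tert-butyldimethylsilyl chloride, CC(C)(C)[Si](C)(C)Cl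
Why: Selective silylation of the primary hydroxyl over the hindered, electron-poor allylic secondary one.

Step 11
Reactants: 8 2,4-dimethoxy-7-methyl-5-oxocyclohepta-1,3,6-triene-1-carbaldehyde; 14 (2R,3E)-1-[(tert-butyldimethylsilyl)oxy]-4-(phenylsulfonyl)but-3-en-2-ol
Product: 15 2-{[(2R,3E)-1-[(tert-butyldimethylsilyl)oxy]-4-(phenylsulfonyl)but-3-en-2-yl]oxy}-4-methoxy-7-methyl-5-oxocyclohepta-1,3,6-triene-1-carbaldehyde
Conditions: pyridinium p-toluenesulfonate (cat.), 4 Å molecular sieves, PhMe, 80 °C
Reagents that add atoms: none
Why: Acid-catalysed addition–elimination (vinylogous transesterification) at a6 of the β-methoxy enal, driven by sequestering methanol; the carbinol C–O bond is not broken, so C2 is formed with retention, and no alkoxide arises that could move the silyl group or attack the vinyl sulfone.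

Step 12
Reactants: 15 2-{[(2R,3E)-1-[(tert-butyldimethylsilyl)oxy]-4-(phenylsulfonyl)but-3-en-2-yl]oxy}-4-methoxy-7-methyl-5-oxocyclohepta-1,3,6-triene-1-carbaldehyde
Product: 16 (2R,3S)-2-{[(tert-butyldimethylsilyl)oxy]methyl}-8-methoxy-5-methyl-3-[(phenylsulfonyl)methyl]-2,3-dihydrocyclohepta[b]pyran-4,7-dione (2,3-trans)
Conditions: aminoindanol-derived N-pentafluorophenyl triazolium tetrafluoroborate (20 mol %, the antipode matched to C2), KN(SiMe3)2 (18 mol %), PhMe, 0 °C to rt
Reagents that add atoms: none
Why: The free carbene adds to the a7 aldehyde and proton transfer gives the Breslow enaminol, an acyl-anion equivalent at C4; this adds to the β-carbon of the tethered vinyl sulfone, the α-sulfonyl carbanion is protonated and the carbene is expelled, leaving the C4 ketone. The closest known reaction type is the carbene-catalysed intramolecular Stetter reaction of salicylaldehyde ethers carrying an O-tethered Michael acceptor to chroman-4-ones; vinyl sulfones are established Stetter acceptors, and a β-alkoxy enal on a tropone is the troponoid counterpart of a salicylaldehyde ether. Ring B closes in the 6-exo-trig mode, with the O1–C2 ether already in place. The new C3 centre is controlled by the catalyst, whose indane wall shields one face of the enaminol and which is used in the antipode that reinforces the bias of C2 (silyloxymethyl group pseudo-equatorial in a chair-like transition state), so the sulfonylmethyl group should come out trans to it; trans is also the thermodynamic arrangement α to the ketone. C2 is not touched. The step needs chemoselectivity for the aldehyde over the tropone carbonyl and the vinylogous ester carbon a6, and cyclisation over benzoin-type dimerisation: only the aldehyde can give a Breslow intermediate, and the tether on the neighbouring oxygen holds the electron-poor alkene within reach. The base is kept below the amount of triazolium salt so that no free amide remains to deprotonate C2–H or to cause E1cB loss of sulfinate from 16.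

Step 13
Reactants: 16 (2R,3S)-2-{[(tert-butyldimethylsilyl)oxy]methyl}-8-methoxy-5-methyl-3-[(phenylsulfonyl)methyl]-2,3-dihydrocyclohepta[b]pyran-4,7-dione
Product: 17 (2R)-2-{[(tert-butyldimethylsilyl)oxy]methyl}-8-methoxy-5-methyl-3-methylidene-2,3-dihydrocyclohepta[b]pyran-4,7-dione
Conditions: Et3N, CH2Cl2–aq. NaHCO3 (two-phase), 0 °C to rt
Reagents that add atoms: none
Why: E1cB loss of benzenesulfinate from the β-sulfonyl ketone, chosen because electron-transfer desulfonylation would reduce the tropone first; the exocyclic C–S bond aligns with the enolate far better than the ring C2–O1 bond, which should therefore be spared. C3 becomes trigonal here and is set again in step 14.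

Step 14
Reactants: 17 (2R)-2-{[(tert-butyldimethylsilyl)oxy]methyl}-8-methoxy-5-methyl-3-methylidene-2,3-dihydrocyclohepta[b]pyran-4,7-dione
Product: 18 (2R,3S)-2-{[(tert-butyldimethylsilyl)oxy]methyl}-8-methoxy-3,5-dimethyl-2,3-dihydrocyclohepta[b]pyran-4,7-dione (2,3-trans)
Conditions: Cu(OAc)2·H2O (cat.), 1,2-(Ph2P)2C6H4, (HMe2Si)2O, t-BuOH, PhMe, rt; then (+)-camphorsulfonic acid (cat.), CHCl3, 40 °C
Reagents that add atoms: none
Why: Copper hydride 1,4-reduction of the very reactive α-methylene ketone (the donor-substituted tropone is a much poorer acceptor) makes the C3 methyl; acid-mediated enolisation then converges the C3 epimers on the trans isomer, the thermodynamic one for 2,3-dialkylchroman-4-ones. Acid and not base is used so that no enolate forms that could expel the a6 oxygen and erode C2.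

Step 15
Reactants: 18 (2R,3S)-2-{[(tert-butyldimethylsilyl)oxy]methyl}-8-methoxy-3,5-dimethyl-2,3-dihydrocyclohepta[b]pyran-4,7-dione
Product: 19 (2R,3R,4RS)-2-{[(tert-butyldimethylsilyl)oxy]methyl}-4-hydroxy-8-methoxy-3,5-dimethyl-3,4-dihydrocyclohepta[b]pyran-7(2H)-one (C4 epimers, configuration immaterial)
Conditions: NaBH4, CeCl3·7H2O, MeOH–THF, −40 °C
Reagents that add atoms: none
Why: Luche 1,2-reduction of the ketone; the hard, cerium-activated hydride at low temperature should leave the donor-substituted tropone alone, and C3 is no longer epimerisable afterwards.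

Step 16
Reactants: 19 (2R,3R,4RS)-2-{[(tert-butyldimethylsilyl)oxy]methyl}-4-hydroxy-8-methoxy-3,5-dimethyl-3,4-dihydrocyclohepta[b]pyran-7(2H)-one
Product: 20 O-[(2R,3R,4RS)-2-{[(tert-butyldimethylsilyl)oxy]methyl}-8-methoxy-3,5-dimethyl-7-oxo-2,3,4,7-tetrahydrocyclohepta[b]pyran-4-yl] 1H-imidazole-1-carbothioate
Conditions: 1,1′-thiocarbonyldiimidazole, DMAP (cat.), ClCH2CH2Cl, 60 °C
Reagents that add atoms: 1,1′-thiocarbonyldiimidazole, S=C(n1ccnc1)n1ccnc1
Why: Thioacylation of the secondary alcohol under neutral conditions prepares the radical deoxygenation.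

Step 17
Reactants: 20 O-[(2R,3R,4RS)-2-{[(tert-butyldimethylsilyl)oxy]methyl}-8-methoxy-3,5-dimethyl-7-oxo-2,3,4,7-tetrahydrocyclohepta[b]pyran-4-yl] 1H-imidazole-1-carbothioate
Product: 21 (2R,3R)-2-{[(tert-butyldimethylsilyl)oxy]methyl}-8-methoxy-3,5-dimethyl-3,4-dihydrocyclohepta[b]pyran-7(2H)-one
Conditions: Bu3SnH, AIBN (cat.), PhMe, 90 °C
Reagents that add atoms: none
Why: Barton–McCombie deoxygenation; the ring-stabilised C4 radical is reduced without involving C3, whereas a C4 cation beside a protonated tropone would form poorly and could lose the C3 proton.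

Step 18
Reactants: 21 (2R,3R)-2-{[(tert-butyldimethylsilyl)oxy]methyl}-8-methoxy-3,5-dimethyl-3,4-dihydrocyclohepta[b]pyran-7(2H)-one
Product: 22 (2R,3R)-2-(hydroxymethyl)-8-methoxy-3,5-dimethyl-3,4-dihydrocyclohepta[b]pyran-7(2H)-one
Conditions: Bu4NF, AcOH, THF, 0 °C
Reagents that add atoms: none
Why: Fluoride desilylation, buffered so that no basic alkoxide or hydroxide meets the vinylogous ester.

Step 19
Reactants: 22 (2R,3R)-2-(hydroxymethyl)-8-methoxy-3,5-dimethyl-3,4-dihydrocyclohepta[b]pyran-7(2H)-one
Product: 23 (2R,3R)-8-methoxy-3,5-dimethyl-7-oxo-2,3,4,7-tetrahydrocyclohepta[b]pyran-2-carbaldehyde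
Conditions: Dess–Martin periodinane, NaHCO3, CH2Cl2, 0 °C; used at once
Reagents that add atoms: none
Why: Neutral periodinane oxidation gives the α-aryloxy aldehyde without the base that could epimerise C2.

Step 20
Reactants: 23 (2R,3R)-8-methoxy-3,5-dimethyl-7-oxo-2,3,4,7-tetrahydrocyclohepta[b]pyran-2-carbaldehyde
Product: 24 (2R,3R)-2-[(E)-2-iodoethenyl]-8-methoxy-3,5-dimethyl-3,4-dihydrocyclohepta[b]pyran-7(2H)-one
Conditions: CrCl2, CHI3, THF–dioxane, 0 °C to rt
Reagents that add atoms: iodoform, IC(I)I
Why: Takai iodo-olefination forms C5=C6; it is non-basic, E-selective for α-branched aldehydes, and CrCl2 is far too weak a reductant to touch the tropone.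

Step 21
Reactants: 10 (4S)-2,2-dimethyl-1,3-dioxolane-4-carbaldehyde
Product: 25 (4R)-4-ethenyl-2,2-dimethyl-1,3-dioxolane
Conditions: Ph3PCH3Br, KN(SiMe3)2, THF, −78 to 0 °C
Reagents that add atoms: methyltriphenylphosphonium bromide, C[P+](c1ccccc1)(c1ccccc1)c1ccccc1.[Br-]
Why: Wittig methylenation of the same chiral-pool aldehyde, which should proceed without racemisation at low temperature.

Step 22
Reactants: 25 (4R)-4-ethenyl-2,2-dimethyl-1,3-dioxolane; 7 5-bromo-2,4-dimethoxy-6-methylcyclohepta-2,4,6-trien-1-one
Product: 27 5-{2-[(4R)-2,2-dimethyl-1,3-dioxolan-4-yl]ethyl}-2,4-dimethoxy-6-methylcyclohepta-2,4,6-trien-1-one, via B-alkyl-9-BBN adduct 26 (not isolated)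
Conditions: 9-BBN, THF, rt; then 7, Pd(dppf)Cl2, AsPh3, Cs2CO3, DMF–H2O, rt to 50 °C
Reagents that add atoms: none
Why: Anti-Markovnikov hydroboration followed by B-alkyl Suzuki–Miyaura coupling at the C–Br bond forms a7′–C4′ and brings in the saturated C4′–C3′ chain with the C2′ oxygen stereocentre from the chiral pool.

Step 23
Reactants: 27 5-{2-[(4R)-2,2-dimethyl-1,3-dioxolan-4-yl]ethyl}-2,4-dimethoxy-6-methylcyclohepta-2,4,6-trien-1-one
Product: 29 (2R)-2-(hydroxymethyl)-8-methoxy-5-methyl-3,4-dihydrocyclohepta[b]pyran-7(2H)-one, via diol 28 (not isolated)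
Conditions: pyridinium p-toluenesulfonate, MeOH, 45 °C; evaporate; then (+)-camphorsulfonic acid (cat.), 4 Å molecular sieves, PhMe, 90 °C
Reagents that add atoms: none
Why: Acetal exchange frees the diol, whose secondary hydroxyl then replaces the a6′ methoxy group by acid-catalysed addition–elimination on the vinylogous ester; the six-membered ring should win over the seven-membered one from the primary hydroxyl under these reversible conditions, and C2′ keeps its configuration because its C–O bond is not broken.

Step 24
Reactants: 29 (2R)-2-(hydroxymethyl)-8-methoxy-5-methyl-3,4-dihydrocyclohepta[b]pyran-7(2H)-one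
Product: 30 (2R)-8-methoxy-5-methyl-7-oxo-2,3,4,7-tetrahydrocyclohepta[b]pyran-2-carbaldehyde
Conditions: Dess–Martin periodinane, NaHCO3, CH2Cl2, 0 °C; used at once
Reagents that add atoms: none
Why: Neutral periodinane oxidation, as in step 19, avoids epimerising the α-aryloxy aldehyde.

Step 25
Reactants: 30 (2R)-8-methoxy-5-methyl-7-oxo-2,3,4,7-tetrahydrocyclohepta[b]pyran-2-carbaldehyde
Product: 31 (2R)-8-methoxy-5-methyl-2-[(E)-2-(4,4,5,5-tetramethyl-1,3,2-dioxaborolan-2-yl)ethenyl]-3,4-dihydrocyclohepta[b]pyran-7(2H)-one
Conditions: CrCl2, Cl2CHB(pin), LiI, THF, rt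
Reagents that add atoms: 2-(dichloromethyl)-4,4,5,5-tetramethyl-1,3,2-dioxaborolane, CC1(C)OB(C(Cl)Cl)OC1(C)C
Why: Takai–Utimoto boryl olefination forms C7=C8 with high E selectivity under non-basic conditions.

Step 26
Reactants: 24 (2R,3R)-2-[(E)-2-iodoethenyl]-8-methoxy-3,5-dimethyl-3,4-dihydrocyclohepta[b]pyran-7(2H)-one; 31 (2R)-8-methoxy-5-methyl-2-[(E)-2-(4,4,5,5-tetramethyl-1,3,2-dioxaborolan-2-yl)ethenyl]-3,4-dihydrocyclohepta[b]pyran-7(2H)-one
Product: 32 (2R,3R)-8-methoxy-2-{(1E,3E)-4-[(2R)-8-methoxy-5-methyl-7-oxo-2,3,4,7-tetrahydrocyclohepta[b]pyran-2-yl]buta-1,3-dien-1-yl}-3,5-dimethyl-3,4-dihydrocyclohepta[b]pyran-7(2H)-one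
Conditions: Pd(PPh3)4 (cat.), K3PO4 (aq.), THF, rt to 40 °C
Reagents that add atoms: none
Why: Suzuki–Miyaura coupling of the alkenyl iodide with the alkenyl boronate forms C6–C7 with retention of both alkene geometries; oxidative addition at the C–I bond is far faster than any reaction at the tropone ethers.

Step 27
Reactants: 32 (2R,3R)-8-methoxy-2-{(1E,3E)-4-[(2R)-8-methoxy-5-methyl-7-oxo-2,3,4,7-tetrahydrocyclohepta[b]pyran-2-yl]buta-1,3-dien-1-yl}-3,5-dimethyl-3,4-dihydrocyclohepta[b]pyran-7(2H)-one
Product: 33 CNP0332980.1, (2R,3R)-8-hydroxy-2-{(1E,3E)-4-[(2R)-8-hydroxy-5-methyl-7-oxo-2,3,4,7-tetrahydrocyclohepta[b]pyran-2-yl]buta-1,3-dien-1-yl}-3,5-dimethyl-3,4-dihydrocyclohepta[b]pyran-7(2H)-one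
Conditions: LiOH, THF–H2O, 40 °C; then NaH2PO4 to pH 5
Reagents that add atoms: lithium hydroxide, [Li+].[OH-]
Why: 2-Methoxytropones are vinylogous esters: hydroxide adds to the methoxy-bearing ring carbon and expels methoxide, and the resulting tropolonate resists further attack. Base is preferred to acid because the C2–O1 and C2′–O1′ bonds are dienylic ethers with a good leaving group.

## Compound list

1 | 2-methylanisole | COc1ccccc1C | starting material
2 | 1-methoxy-2-methylcyclohexa-1,4-diene | COC1=C(C)CC=CC1 | intermediate
3 | 7,7-dibromo-1-methoxy-6-methylbicyclo[4.1.0]hept-3-ene (racemic) | COC12CC=CCC1(C)C2(Br)Br | intermediate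
4 | 7,7-dibromo-1-methoxy-6-methylbicyclo[4.1.0]heptane-3,4-diol (cis-diol, racemic) | COC12CC(O)C(O)CC1(C)C2(Br)Br | intermediate
5 | 7,7-dibromo-1-methoxy-6-methylbicyclo[4.1.0]heptane-3,4-dione | COC12CC(=O)C(=O)CC1(C)C2(Br)Br | intermediate (not isolated)
6 | 5-bromo-2-hydroxy-4-methoxy-6-methylcyclohepta-2,4,6-trien-1-one | Cc1cc(=O)c(O)cc(OC)c1Br | intermediate
7 | 5-bromo-2,4-dimethoxy-6-methylcyclohepta-2,4,6-trien-1-one | Cc1cc(=O)c(OC)cc(OC)c1Br | intermediate
8 | 2,4-dimethoxy-7-methyl-5-oxocyclohepta-1,3,6-triene-1-carbaldehyde | Cc1cc(=O)c(OC)cc(OC)c1C=O | intermediate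
9 | (R)-solketal, [(4R)-2,2-dimethyl-1,3-dioxolan-4-yl]methanol | OC[C@@H]1COC(C)(C)O1 | starting material
10 | (4S)-2,2-dimethyl-1,3-dioxolane-4-carbaldehyde | O=C[C@@H]1COC(C)(C)O1 | intermediate
11 | diethyl [(phenylsulfonyl)methyl]phosphonate | CCOP(=O)(CS(=O)(=O)c1ccccc1)OCC | starting material
12 | (4R)-2,2-dimethyl-4-[(E)-2-(phenylsulfonyl)ethenyl]-1,3-dioxolane | O=S(=O)(c1ccccc1)/C=C/[C@@H]1COC(C)(C)O1 | intermediate
13 | (2R,3E)-4-(phenylsulfonyl)but-3-ene-1,2-diol | OC[C@H](O)/C=C/S(=O)(=O)c1ccccc1 | intermediate
14 | (2R,3E)-1-[(tert-butyldimethylsilyl)oxy]-4-(phenylsulfonyl)but-3-en-2-ol | CC(C)(C)[Si](C)(C)OC[C@H](O)/C=C/S(=O)(=O)c1ccccc1 | intermediate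
15 | 2-{[(2R,3E)-1-[(tert-butyldimethylsilyl)oxy]-4-(phenylsulfonyl)but-3-en-2-yl]oxy}-4-methoxy-7-methyl-5-oxocyclohepta-1,3,6-triene-1-carbaldehyde | Cc1cc(=O)c(OC)cc(O[C@@H](CO[Si](C)(C)C(C)(C)C)/C=C/S(=O)(=O)c2ccccc2)c1C=O | intermediate
16 | (2R,3S)-2-{[(tert-butyldimethylsilyl)oxy]methyl}-8-methoxy-5-methyl-3-[(phenylsulfonyl)methyl]-2,3-dihydrocyclohepta[b]pyran-4,7-dione | Cc1cc(=O)c(OC)cc2c1C(=O)[C@@H](CS(=O)(=O)c1ccccc1)[C@H](CO[Si](C)(C)C(C)(C)C)O2 | intermediate
17 | (2R)-2-{[(tert-butyldimethylsilyl)oxy]methyl}-8-methoxy-5-methyl-3-methylidene-2,3-dihydrocyclohepta[b]pyran-4,7-dione | Cc1cc(=O)c(OC)cc2c1C(=O)C(=C)[C@H](CO[Si](C)(C)C(C)(C)C)O2 | intermediate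
18 | (2R,3S)-2-{[(tert-butyldimethylsilyl)oxy]methyl}-8-methoxy-3,5-dimethyl-2,3-dihydrocyclohepta[b]pyran-4,7-dione | Cc1cc(=O)c(OC)cc2c1C(=O)[C@@H](C)[C@H](CO[Si](C)(C)C(C)(C)C)O2 | intermediate
19 | (2R,3R,4RS)-2-{[(tert-butyldimethylsilyl)oxy]methyl}-4-hydroxy-8-methoxy-3,5-dimethyl-3,4-dihydrocyclohepta[b]pyran-7(2H)-one | Cc1cc(=O)c(OC)cc2c1C(O)[C@@H](C)[C@H](CO[Si](C)(C)C(C)(C)C)O2 | intermediate
20 | O-[(2R,3R,4RS)-2-{[(tert-butyldimethylsilyl)oxy]methyl}-8-methoxy-3,5-dimethyl-7-oxo-2,3,4,7-tetrahydrocyclohepta[b]pyran-4-yl] 1H-imidazole-1-carbothioate | Cc1cc(=O)c(OC)cc2c1C(OC(=S)n1ccnc1)[C@@H](C)[C@H](CO[Si](C)(C)C(C)(C)C)O2 | intermediate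
21 | (2R,3R)-2-{[(tert-butyldimethylsilyl)oxy]methyl}-8-methoxy-3,5-dimethyl-3,4-dihydrocyclohepta[b]pyran-7(2H)-one | Cc1cc(=O)c(OC)cc2c1C[C@@H](C)[C@H](CO[Si](C)(C)C(C)(C)C)O2 | intermediate
22 | (2R,3R)-2-(hydroxymethyl)-8-methoxy-3,5-dimethyl-3,4-dihydrocyclohepta[b]pyran-7(2H)-one | Cc1cc(=O)c(OC)cc2c1C[C@@H](C)[C@H](CO)O2 | intermediate
23 | (2R,3R)-8-methoxy-3,5-dimethyl-7-oxo-2,3,4,7-tetrahydrocyclohepta[b]pyran-2-carbaldehyde | Cc1cc(=O)c(OC)cc2c1C[C@@H](C)[C@H](C=O)O2 | intermediate
24 | (2R,3R)-2-[(E)-2-iodoethenyl]-8-methoxy-3,5-dimethyl-3,4-dihydrocyclohepta[b]pyran-7(2H)-one | Cc1cc(=O)c(OC)cc2c1C[C@@H](C)[C@H](/C=C/I)O2 | intermediate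
25 | (4R)-4-ethenyl-2,2-dimethyl-1,3-dioxolane | C=C[C@@H]1COC(C)(C)O1 | intermediate
26 | 9-{2-[(4R)-2,2-dimethyl-1,3-dioxolan-4-yl]ethyl}-9-borabicyclo[3.3.1]nonane | C1CCC2CCCC1B2CC[C@@H]1COC(C)(C)O1 | intermediate (not isolated)
27 | 5-{2-[(4R)-2,2-dimethyl-1,3-dioxolan-4-yl]ethyl}-2,4-dimethoxy-6-methylcyclohepta-2,4,6-trien-1-one | Cc1cc(=O)c(OC)cc(OC)c1CC[C@@H]1COC(C)(C)O1 | intermediate
28 | 5-[(3R)-3,4-dihydroxybutyl]-2,4-dimethoxy-6-methylcyclohepta-2,4,6-trien-1-one | Cc1cc(=O)c(OC)cc(OC)c1CC[C@@H](O)CO | intermediate (not isolated)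
29 | (2R)-2-(hydroxymethyl)-8-methoxy-5-methyl-3,4-dihydrocyclohepta[b]pyran-7(2H)-one | OC[C@H]1CCc2c(C)cc(=O)c(OC)cc2O1 | intermediate
30 | (2R)-8-methoxy-5-methyl-7-oxo-2,3,4,7-tetrahydrocyclohepta[b]pyran-2-carbaldehyde | O=C[C@H]1CCc2c(C)cc(=O)c(OC)cc2O1 | intermediate
31 | (2R)-8-methoxy-5-methyl-2-[(E)-2-(4,4,5,5-tetramethyl-1,3,2-dioxaborolan-2-yl)ethenyl]-3,4-dihydrocyclohepta[b]pyran-7(2H)-one | CC1(C)OB(/C=C/[C@H]2CCc3c(C)cc(=O)c(OC)cc3O2)OC1(C)C | intermediate
32 | (2R,3R)-8-methoxy-2-{(1E,3E)-4-[(2R)-8-methoxy-5-methyl-7-oxo-2,3,4,7-tetrahydrocyclohepta[b]pyran-2-yl]buta-1,3-dien-1-yl}-3,5-dimethyl-3,4-dihydrocyclohepta[b]pyran-7(2H)-one | Cc1cc(=O)c(OC)cc2c1C[C@@H](C)[C@H](/C=C/C=C/[C@H]1CCc3c(C)cc(=O)c(OC)cc3O1)O2 | intermediate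
33 | CNP0332980.1, (2R,3R)-8-hydroxy-2-{(1E,3E)-4-[(2R)-8-hydroxy-5-methyl-7-oxo-2,3,4,7-tetrahydrocyclohepta[b]pyran-2-yl]buta-1,3-dien-1-yl}-3,5-dimethyl-3,4-dihydrocyclohepta[b]pyran-7(2H)-one | Cc1cc(=O)c(O)cc2c1C[C@@H](C)[C@H](/C=C/C=C/[C@H]1CCc3c(C)cc(=O)c(O)cc3O1)O2 | target

Total step count: 27 steps.
Longest linear sequence: 18 steps (steps 1–6, 11–20, 26 and 27, from 1 to 33).

## Steps least certain to work

**Step 12 (key step).** The Breslow intermediate may be diverted: the tropone ring is only weakly aromatic, so protonation through the homoenolate form at a6 can compete; the carbene may also be consumed by addition to the vinyl sulfone. Fallback: starting from 15, generate the acyl radical by hydrogen abstraction from the aldehyde (dilauroyl peroxide or di-tert-butyl hyponitrite, PhCl, 60–80 °C). It adds 6-exo-trig to the vinyl sulfone, and the α-sulfonyl radical carries the chain by abstracting the next aldehyde hydrogen; this is the known peroxide-initiated radical hydroacylation of electron-poor alkenes. The route is rejoined at 16, whose C3 epimers converge in step 13. No new compound is made.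

**Step 6.** Oxidative addition at the doubly flanked C–Br bond may be slow, and hydrodebromination by a palladium hydride may take over. Fallback: starting from 7, a Stille coupling with tributyl(vinyl)stannane (Pd(PPh3)4, PhMe, 90 °C) gives 5-ethenyl-2,4-dimethoxy-6-methylcyclohepta-2,4,6-trien-1-one F1. Its monosubstituted alkene is then cleaved (OsO4 cat., NaIO4, 2,6-lutidine, dioxane–H2O) in preference to the ring double bonds, rejoining the route at 8.

**Step 11.** The alkoxy exchange may stall at an unfavourable equilibrium, the aldehyde may be tied up as an acetal, or the a4 methoxy group may exchange as well. Fallback: starting from 8, the a6 methoxy group is hydrolysed (1 M HCl, THF) to 2-hydroxy-4-methoxy-7-methyl-5-oxocyclohepta-1,3,6-triene-1-carbaldehyde F2. This is converted with (COCl)2 and catalytic DMF into 2-chloro-4-methoxy-7-methyl-5-oxocyclohepta-1,3,6-triene-1-carbaldehyde F3. The sodium alkoxide of 14 (NaH, THF, −40 °C) then displaces chloride by addition–elimination, rejoining the route at 15. The weak points of this path are silyl migration in the alkoxide and chlorination at the wrong oxygen of the vinylogous acid.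

**Step 14.** Two processes threaten it: migration of the exocyclic double bond of 17 into the ring, which would destroy C2, and an equilibrium at C3 that leaves much of the cis isomer. Fallback: starting from 16, keep C3 as set in step 12. Luche reduction gives (2R,3R,4RS)-2-{[(tert-butyldimethylsilyl)oxy]methyl}-4-hydroxy-8-methoxy-5-methyl-3-[(phenylsulfonyl)methyl]-3,4-dihydrocyclohepta[b]pyran-7(2H)-one F4. Thioacylation as in step 16 gives its O-(imidazol-1-ylthiocarbonyl) derivative F5, and Bu3SnH/AIBN gives (2R,3R)-2-{[(tert-butyldimethylsilyl)oxy]methyl}-8-methoxy-5-methyl-3-[(phenylsulfonyl)methyl]-3,4-dihydrocyclohepta[b]pyran-7(2H)-one F6. Reductive desulfonylation (SmI2, HMPA, THF–MeOH, −78 °C) rejoins the route at 21. The weak point is competing electron transfer to the tropone.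

**Step 17.** The stannyl radical may add to the tropone, or the thiocarbonyl ester may undergo thermal syn-elimination towards C3. Fallback: starting from 19, ionic hydrogenation (Et3SiH, BF3·OEt2, CH2Cl2, −40 °C) rejoins the route at 21. It needs a large excess of silane so that the C4 cation is trapped before it loses the C3 proton. No new compound is made.

**Step 23.** Addition–elimination at a6′ lacks the activation by a formyl group that step 11 enjoys and may be sluggish, or the methoxy groups may be lost by hydrolysis. Fallback: starting from 27, the acetonide is removed as before to 28 and the primary hydroxyl is silylated (t-BuMe2SiCl, imidazole) to give 5-[(3R)-4-[(tert-butyldimethylsilyl)oxy]-3-hydroxybutyl]-2,4-dimethoxy-6-methylcyclohepta-2,4,6-trien-1-one F7. Its sodium alkoxide (NaH, THF, 0 °C to rt) displaces the a6′ methoxy group to give (2R)-2-{[(tert-butyldimethylsilyl)oxy]methyl}-8-methoxy-5-methyl-3,4-dihydrocyclohepta[b]pyran-7(2H)-one F8. Bu4NF then rejoins the route at 29.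

## Further compounds

F0 | step 12 | none | none
F1 | step 6 | 5-ethenyl-2,4-dimethoxy-6-methylcyclohepta-2,4,6-trien-1-one | Cc1cc(=O)c(OC)cc(OC)c1C=C
F2 | step 11 | 2-hydroxy-4-methoxy-7-methyl-5-oxocyclohepta-1,3,6-triene-1-carbaldehyde | Cc1cc(=O)c(OC)cc(O)c1C=O
F3 | step 11 | 2-chloro-4-methoxy-7-methyl-5-oxocyclohepta-1,3,6-triene-1-carbaldehyde | Cc1cc(=O)c(OC)cc(Cl)c1C=O
F4 | step 14 | (2R,3R,4RS)-2-{[(tert-butyldimethylsilyl)oxy]methyl}-4-hydroxy-8-methoxy-5-methyl-3-[(phenylsulfonyl)methyl]-3,4-dihydrocyclohepta[b]pyran-7(2H)-one | Cc1cc(=O)c(OC)cc2c1C(O)[C@@H](CS(=O)(=O)c1ccccc1)[C@H](CO[Si](C)(C)C(C)(C)C)O2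
F5 | step 14 | O-[(2R,3R,4RS)-2-{[(tert-butyldimethylsilyl)oxy]methyl}-8-methoxy-5-methyl-7-oxo-3-[(phenylsulfonyl)methyl]-2,3,4,7-tetrahydrocyclohepta[b]pyran-4-yl] 1H-imidazole-1-carbothioate | Cc1cc(=O)c(OC)cc2c1C(OC(=S)n1ccnc1)[C@@H](CS(=O)(=O)c1ccccc1)[C@H](CO[Si](C)(C)C(C)(C)C)O2
F6 | step 14 | (2R,3R)-2-{[(tert-butyldimethylsilyl)oxy]methyl}-8-methoxy-5-methyl-3-[(phenylsulfonyl)methyl]-3,4-dihydrocyclohepta[b]pyran-7(2H)-one | Cc1cc(=O)c(OC)cc2c1C[C@@H](CS(=O)(=O)c1ccccc1)[C@H](CO[Si](C)(C)C(C)(C)C)O2
F0 | step 17 | none | none
F7 | step 23 | 5-[(3R)-4-[(tert-butyldimethylsilyl)oxy]-3-hydroxybutyl]-2,4-dimethoxy-6-methylcyclohepta-2,4,6-trien-1-one | Cc1cc(=O)c(OC)cc(OC)c1CC[C@@H](O)CO[Si](C)(C)C(C)(C)C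
F8 | step 23 | (2R)-2-{[(tert-butyldimethylsilyl)oxy]methyl}-8-methoxy-5-methyl-3,4-dihydrocyclohepta[b]pyran-7(2H)-one | CC(C)(C)[Si](C)(C)OC[C@H]1CCc2c(C)cc(=O)c(OC)cc2O1
A1 | alternative 1 | (2R,3R)-3,5-dimethyl-8-[(triethylsilyl)oxy]-2-{[(triisopropylsilyl)oxy]methyl}-2,3,4,9-tetrahydrocyclohepta[b]pyran-7(8H)-one | CC1=CC(=O)C(O[Si](CC)(CC)CC)CC2=C1C[C@@H](C)[C@H](CO[Si](C(C)C)(C(C)C)C(C)C)O2
A2 | alternative 1 | 1-[(2R,3R)-3-methyl-5-(prop-1-en-2-yl)-2-{[(triisopropylsilyl)oxy]methyl}-3,4-dihydro-2H-pyran-6-yl]-2-[(triethylsilyl)oxy]pent-4-en-3-one | C=CC(=O)C(O[Si](CC)(CC)CC)CC1=C(C(C)=C)C[C@@H](C)[C@H](CO[Si](C(C)C)(C(C)C)C(C)C)O1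
A3 | alternative 2 | (2R,3S)-8-methoxy-2-{(1E,3E)-4-[(2R)-8-methoxy-5-methyl-4,7-dioxo-2,3,4,7-tetrahydrocyclohepta[b]pyran-2-yl]buta-1,3-dien-1-yl}-3,5-dimethyl-2,3-dihydrocyclohepta[b]pyran-4,7-dione | Cc1cc(=O)c(OC)cc2c1C(=O)[C@@H](C)[C@H](/C=C/C=C/[C@H]1CC(=O)c3c(C)cc(=O)c(OC)cc3O1)O2
A4 | alternative 2 | (1E,3E)-1,4-bis(4,4,5,5-tetramethyl-1,3,2-dioxaborolan-2-yl)buta-1,3-diene | CC1(C)OB(/C=C/C=C/B2OC(C)(C)C(C)(C)O2)OC1(C)C
A5 | alternative 2 | 8-methoxy-3,5-dimethylcyclohepta[b]pyran-4,7-dione | Cc1cc(=O)c(OC)cc2occ(C)c(=O)c12
A6 | alternative 2 | 8-methoxy-5-methylcyclohepta[b]pyran-4,7-dione | Cc1cc(=O)c(OC)cc2occc(=O)c12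
A7 | alternative 3 | oxygen-bridged cycloheptadienone fused to ring B, with (2R,3R)-2-{[(tert-butyldimethylsilyl)oxy]methyl}-3-methyl substitution and a4–a7 oxygen bridge | CC1=CC(=O)C2C=C3C1(O2)C[C@@H](C)[C@H](CO[Si](C)(C)C(C)(C)C)O3
A8 | alternative 3 | 2-{(2R,3R)-4-[(tert-butyldimethylsilyl)oxy]-3-(ethynyloxy)-2-methylbutyl}-3-methyl-5-oxo-5,6-dihydro-2H-pyran-2-yl acetate | CC(=O)OC1(C[C@@H](C)[C@H](CO[Si](C)(C)C(C)(C)C)OC#C)OCC(=O)C=C1C
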